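The plan cuts the bond between ring carbon C3 (the CH flanked by the acetoxy carbon C4 and the formyl-bearing C2) and side-chain carbon C10 (CH–CH3). The segment C19(formyl)–C2–C3–C4, oxygenated at both ends, is disguised as a furan: 5-hydroxyfuranone and (S,E)-pent-3-en-2-ol give a 2-silyloxy-5-allyloxyfuran whose dearomative Claisen rearrangement forms C3–C10, sets both stereocentres through a chair by 1,3-chirality transfer, and leaves C4 and C19 differentiated, so hydride gives one butyrolactone. Lactone aldol, propargylation, B-alkyl Suzuki closure of the nine-membered ring and triflate formylation complete the dialdehyde.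

Key step: step 3

Remark: labels follow the target (ring C1 = C bearing the conjugated CHO C18, C2 = CH–CHO (C19), C3, C4 = CH–OAc, C5, C6(CH3)=C7, C8, C9=; C10 = side-chain CH–CH3); the acetal carbons of 4 and 17 and carbinol C1 of 14–27 are carried as epimer mixtures (undefined in the SMILES) because they are erased later.

Step 1
Reactants: 1 (E)-pent-3-en-2-ol (racemic)
Product: 2 (2S,3E)-pent-3-en-2-ol
Conditions: CAL-B (Novozym 435), vinyl acetate, MTBE, 25 °C, to about 55 % conversion; separation from the acetate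
Reagents that add atoms: none
Why: Lipase-catalysed kinetic resolution by transesterification, in which the enzyme should acylate the (R)-alcohol preferentially so that the (S)-alcohol is recovered once conversion passes one half.

Step 2
Reactants: 2 (2S,3E)-pent-3-en-2-ol; 3 5-hydroxyfuran-2(5H)-one
Product: 4 5-{[(2S,3E)-pent-3-en-2-yl]oxy}furan-2(5H)-one (both acetal epimers)
Conditions: PPTS (5 mol %), benzene, reflux, Dean–Stark
Reagents that add atoms: none
Why: Acid-catalysed acetal exchange at the hemiacetal carbon of the pseudo-acid goes through the furanone oxocarbenium ion, so the allylic C–O bond and its configuration should stay untouched, and the unselective new acetal centre is erased in step 3.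

Step 3
Reactants: 4 5-{[(2S,3E)-pent-3-en-2-yl]oxy}furan-2(5H)-one
Product: 8 (4S)-4-[(2R,3E)-pent-3-en-2-yl]oxolan-2-one, via silyloxyfuran 5 (not isolated), via silyl ketene acetal 6 (not isolated), via hydroxy acid 7 (not isolated)
Conditions: KHMDS (0.98 equiv), THF, −78 °C; TBSCl; 23 → 60 °C; LiBH4, 0 °C → rt; 2 M HCl
Reagents that add atoms: none
Why: Deprotonation at the acetal carbon and O-silylation turn the pseudo-ester into the aromatic ketene acetal 5, an allyl 2-furyl ether, which should undergo a concerted suprafacial [3,3] (Claisen) shift through a chair with the carbinol methyl equatorial; the closest known reactions are the Ireland–Claisen rearrangement of allyl silyl ketene acetals and the dearomative Claisen rearrangement of 5-allyloxyoxazoles to azlactones. The C3–C10 bond forms with 1,3-chirality transfer from the (S)-carbinol, and because the furan ring locks C2 trans to the allylic oxygen (equatorial) while the (E)-alkene puts the C10 methyl equatorial, both new stereocentres (C3 and C10, syn along C4–C3–C10–C11) are fixed by that one chair. In 6 only C4 is still a carbonyl (C19 is masked as the silyl ketene acetal), so LiBH4 should reduce C4 alone, and acid work-up closes the γ-lactone 8 by 5-exo-trig acyl substitution of the C4 hydroxyl on the C19 acid. The step needs the [3,3] shift to outrun ionisation of the allylic ether and enolisation of C3–H; a slight deficit of KHMDS, the non-basic by-product HMDS and a neutral thermal rearrangement should secure this.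

Step 4
Reactants: 8 (4S)-4-[(2R,3E)-pent-3-en-2-yl]oxolan-2-one
Product: 9 (4S)-4-[(2R)-but-3-en-2-yl]oxolan-2-one
Conditions: Hoveyda–Grubbs II (5 mol %), ethylene (3 bar), CH2Cl2, 40 °C
Reagents that add atoms: ethylene (C=C)
Why: Ethenolysis (olefin cross-metathesis with ethylene) trims the sacrificial methyl that carried the chirality transfer and should give the terminal vinyl group needed for step 5, the lactone and both stereocentres being inert.

Step 5
Reactants: 9 (4S)-4-[(2R)-but-3-en-2-yl]oxolan-2-one; 10 1-bromo-2-methylprop-1-ene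
Product: 12 (4S)-4-[(2R)-6-methylhept-5-en-2-yl]oxolan-2-one, via alkylborane 11 (not isolated)
Conditions: 9-BBN, THF, 0 °C → rt; then 10, Pd(dppf)Cl2 (5 mol %), aq. K3PO4, DMF, 50 °C; HCl work-up
Reagents that add atoms: none
Why: Anti-Markovnikov hydroboration of the only alkene followed by B-alkyl Suzuki–Miyaura coupling should install the 2-methylpropenyl terminus of the side chain without touching a stereocentre, and the acidic work-up re-closes any opened lactone.

Step 6
Reactants: 12 (4S)-4-[(2R)-6-methylhept-5-en-2-yl]oxolan-2-one; 13 acrolein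
Product: 15 (3R,4R)-3-(1-hydroxyprop-2-en-1-yl)-4-[(2R)-6-methylhept-5-en-2-yl]oxolan-2-one (cis lactone), via trans-aldol lactone 14 (not isolated)
Conditions: LDA, THF, −78 °C; 13; LDA, −78 → −45 °C; AcOH, −78 °C
Reagents that add atoms: none
Why: The lactone-enolate aldol (Zimmerman–Traxler) should add acrolein anti to the C3 side chain, and deprotonating the aldolate to the alkoxide–enolate dianion (Fráter–Seebach type) and protonating it kinetically from the face opposite the C3 substituent then places the hydroxyallyl group cis to that substituent, which is the C2 configuration of the target, while carbinol C1 forms as a mixture that is erased in step 15.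

Step 7
Reactants: 15 cis-aldol lactone
Product: 16 (3R,4R)-3-{1-[(tert-butyldimethylsilyl)oxy]prop-2-en-1-yl}-4-[(2R)-6-methylhept-5-en-2-yl]oxolan-2-one
Conditions: TBSOTf, 2,6-lutidine, CH2Cl2, −78 °C
Reagents that add atoms: tert-butyldimethylsilyl triflate (CC(C)(C)[Si](C)(C)OS(=O)(=O)C(F)(F)F)
Why: Silyl triflate silylation should protect the allylic C1 carbinol under conditions too mild to epimerise C2.

Step 8
Reactants: 16 silyl ether lactone
Product: 18 dithiane alcohol HOCH2(C4)–C3H(side chain)–C2H(1,3-dithian-2-yl)–C1H(OTBS)–CH=CH2 with C2, C3 and C10 as in the target, via lactol 17 (not isolated)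
Conditions: DIBAL-H, CH2Cl2, −78 °C; then HS(CH2)3SH, BF3·OEt2 (cat.), CH2Cl2, −40 °C
Reagents that add atoms: propane-1,3-dithiol (SCCCS)
Why: Partial DIBAL-H reduction should stop at the lactol, whose open hydroxy-aldehyde form is trapped by dithioacetalisation, releasing C4 as a primary alcohol and masking C19 at the aldehyde level without touching C2 or C3.

Step 9
Reactants: 18 dithiane alcohol
Product: 19 aldehyde OHC(C4)–C3H(side chain)–C2H(1,3-dithian-2-yl)–C1H(OTBS)–CH=CH2
Conditions: (COCl)2, DMSO, CH2Cl2, −78 °C; Et3N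
Reagents that add atoms: none
Why: Swern oxidation should give the α-branched aldehyde under conditions cold and brief enough to leave C3 and the dithiane intact.

Step 10
Reactants: 19 aldehyde; 20 4,4,5,5-tetramethyl-2-(propa-1,2-dien-1-yl)-1,3,2-dioxaborolane
Product: 21 homopropargylic alcohol HC≡C–CH2–C4H(OH)–C3H(side chain)–C2H(dithianyl)–C1H(OTBS)–CH=CH2, C4 (R) as in the target
Conditions: 20, (R)-TRIP (10 mol %), 4 Å MS, toluene, 0 °C
Reagents that add atoms: none
Why: Chiral phosphoric acid-catalysed propargylboration (SE2′ addition of the allenylboronate through a six-membered transition state) creates C4, the catalyst antipode being the one expected to give the (R)-carbinol and to override the α-stereocentre.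

Step 11
Reactants: 21 homopropargylic alcohol
Product: 23 (E)-vinyl iodide I–C7H=C6(CH3)–C5H2–C4H(OH)–…, via alkenylalane 22 (not isolated)
Conditions: AlMe3, Cp2ZrCl2, H2O (1 equiv), CH2Cl2, −23 °C; I2, THF, −30 °C
Reagents that add atoms: trimethylaluminium (C[Al](C)C); iodine (II)
Why: Negishi zirconium-catalysed carboalumination should add methyl and aluminium syn across the terminal alkyne (methyl to the internal carbon) and iodinolysis with retention gives the (E)-2-methyl-1-iodoalkene, the terminal alkene reacting far more slowly.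

Step 12
Reactants: 23 vinyl iodide alcohol
Product: 24 C4 acetate of 23
Conditions: Ac2O, pyridine, DMAP (cat.), CH2Cl2, rt
Reagents that add atoms: acetic anhydride (CC(=O)OC(C)=O)
Why: DMAP-catalysed acylation should install the final C4 acetate.

Step 13
Reactants: 24 vinyl iodide acetate
Product: 26 (E)-cyclononene with C1–OTBS, C2-dithianyl, C3 side chain, C4–OAc and C6(CH3)=C7, via alkylborane 25 (not isolated)
Conditions: 9-BBN, THF, rt; then Pd(dppf)Cl2 (20 mol %), AsPh3, Cs2CO3, THF/DMF/H2O, 2 mM, 50 °C
Reagents that add atoms: none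
Why: 9-BBN should hydroborate only the monosubstituted C8=C9 alkene, and intramolecular B-alkyl Suzuki–Miyaura coupling with the (E)-vinyl iodide under high dilution forms the C7–C8 bond with retention of alkene geometry, closing the nine-membered ring.

Step 14
Reactants: 26 silyl ether
Product: 27 ring alcohol (C1–OH)
Conditions: HF·pyridine, pyridine, THF, 0 °C → rt
Reagents that add atoms: none
Why: Fluoride-mediated desilylation should free the C1 carbinol while acetate and dithiane survive buffered HF.

Step 15
Reactants: 27 ring alcohol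
Product: 28 ring ketone (C1=O)
Conditions: (COCl)2, DMSO, CH2Cl2, −78 °C; Et3N
Reagents that add atoms: none
Why: Swern oxidation should convert both C1 epimers into one ketone.

Step 16
Reactants: 28 ring ketone
Product: 29 enol triflate C1(OTf)=C9
Conditions: KHMDS, THF, −78 °C; PhNTf2
Reagents that add atoms: N-phenylbis(trifluoromethanesulfonimide) (O=S(=O)(N(c1ccccc1)S(=O)(=O)C(F)(F)F)C(F)(F)F)
Why: Kinetic deprotonation at the unhindered C9 methylene rather than the tertiary C2–H, followed by O-triflation, should give the ring-cis enol triflate, the only geometry a ring already holding an (E)-alkene can accommodate.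

Step 17
Reactants: 29 enol triflate
Product: 30 enal C1(CHO)=C9 with C19 still as the dithiane
Conditions: Pd(PPh3)4 (10 mol %), CO (1 atm), Bu3SnH (slow addition), THF, 50 °C
Reagents that add atoms: carbon monoxide ([C-]#[O+])
Why: Palladium-catalysed reductive carbonylation (formylation) of the enol triflate with CO and tin hydride should install C18 with retention of geometry, giving the (E)-enal.

Step 18
Reactants: 30 enal dithiane
Product: 31 target dialdehyde
Conditions: MeI, CaCO3, MeCN/H2O (9:1), 40 °C
Reagents that add atoms: water (O)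
Why: S-Methylation followed by hydrolysis (alkylative dithioacetal cleavage) should unmask the C19 aldehyde under near-neutral conditions that do not epimerise C2 or touch the enal and acetate.

Compound list
1 | (E)-pent-3-en-2-ol, racemic | C/C=C/C(C)O | starting material
2 | (2S,3E)-pent-3-en-2-ol | C/C=C/[C@H](C)O | intermediate
3 | 5-hydroxyfuran-2(5H)-one, racemic | O=C1OC(O)C=C1 | starting material
4 | 5-{[(2S,3E)-pent-3-en-2-yl]oxy}furan-2(5H)-one, acetal epimers | C/C=C/[C@H](C)OC1OC(=O)C=C1 | intermediate
5 | tert-butyldimethyl[(5-{[(2S,3E)-pent-3-en-2-yl]oxy}furan-2-yl)oxy]silane | C/C=C/[C@H](C)Oc1ccc(O[Si](C)(C)C(C)(C)C)o1 | intermediate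
6 | (3R)-5-[(tert-butyldimethylsilyl)oxy]-3-[(2R,3E)-pent-3-en-2-yl]furan-2(3H)-one | O=C1OC(O[Si](C)(C)C(C)(C)C)=C[C@H]1[C@H](C)/C=C/C | intermediate
7 | (3S,4R,5E)-3-(hydroxymethyl)-4-methylhept-5-enoic acid | OC[C@@H](CC(=O)O)[C@H](C)/C=C/C | intermediate
8 | (4S)-4-[(2R,3E)-pent-3-en-2-yl]oxolan-2-one | O=C1C[C@H](CO1)[C@H](C)/C=C/C | intermediate
9 | (4S)-4-[(2R)-but-3-en-2-yl]oxolan-2-one | O=C1C[C@H](CO1)[C@H](C)C=C | intermediate
10 | 1-bromo-2-methylprop-1-ene | CC(C)=CBr | starting material
11 | (4S)-4-[(2R)-4-(9-borabicyclo[3.3.1]nonan-9-yl)butan-2-yl]oxolan-2-one | O=C1C[C@H](CO1)[C@H](C)CCB1C2CCCC1CCC2 | intermediate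
12 | (4S)-4-[(2R)-6-methylhept-5-en-2-yl]oxolan-2-one | O=C1C[C@H](CO1)[C@H](C)CCC=C(C)C | intermediate
13 | acrolein (prop-2-enal) | C=CC=O | starting material
14 | (3S,4R)-3-(1-hydroxyprop-2-en-1-yl)-4-[(2R)-6-methylhept-5-en-2-yl]oxolan-2-one (trans, C2 epimer) | O=C1OC[C@H]([C@H](C)CCC=C(C)C)[C@H]1C(O)C=C | intermediate
15 | (3R,4R)-3-(1-hydroxyprop-2-en-1-yl)-4-[(2R)-6-methylhept-5-en-2-yl]oxolan-2-one (cis) | O=C1OC[C@H]([C@H](C)CCC=C(C)C)[C@@H]1C(O)C=C | intermediate
16 | (3R,4R)-3-{1-[(tert-butyldimethylsilyl)oxy]prop-2-en-1-yl}-4-[(2R)-6-methylhept-5-en-2-yl]oxolan-2-one | O=C1OC[C@H]([C@H](C)CCC=C(C)C)[C@@H]1C(O[Si](C)(C)C(C)(C)C)C=C | intermediate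
17 | lactol of 16 (oxolan-2-ol, anomers) | OC1OC[C@H]([C@H](C)CCC=C(C)C)[C@@H]1C(O[Si](C)(C)C(C)(C)C)C=C | intermediate
18 | dithiane alcohol: C4 primary alcohol, C2 bearing 1,3-dithian-2-yl, C1 bearing OTBS and vinyl | OC[C@H]([C@H](C)CCC=C(C)C)[C@@H](C1SCCCS1)C(O[Si](C)(C)C(C)(C)C)C=C | intermediate
19 | C4 aldehyde of 18 | O=C[C@H]([C@H](C)CCC=C(C)C)[C@@H](C1SCCCS1)C(O[Si](C)(C)C(C)(C)C)C=C | intermediate
20 | 4,4,5,5-tetramethyl-2-(propa-1,2-dien-1-yl)-1,3,2-dioxaborolane | C=C=CB1OC(C)(C)C(C)(C)O1 | starting material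
21 | homopropargylic alcohol, C4 (R) | C#CC[C@@H](O)[C@H]([C@H](C)CCC=C(C)C)[C@@H](C1SCCCS1)C(O[Si](C)(C)C(C)(C)C)C=C | intermediate
22 | (E)-alkenyl(dimethyl)alane, C4 O-dimethylaluminium alkoxide | C[Al](C)/C=C(\C)C[C@@H](O[Al](C)C)[C@H]([C@H](C)CCC=C(C)C)[C@@H](C1SCCCS1)C(O[Si](C)(C)C(C)(C)C)C=C | intermediate
23 | (E)-vinyl iodide alcohol | I/C=C(\C)C[C@@H](O)[C@H]([C@H](C)CCC=C(C)C)[C@@H](C1SCCCS1)C(O[Si](C)(C)C(C)(C)C)C=C | intermediate
24 | (E)-vinyl iodide C4 acetate | I/C=C(\C)C[C@@H](OC(C)=O)[C@H]([C@H](C)CCC=C(C)C)[C@@H](C1SCCCS1)C(O[Si](C)(C)C(C)(C)C)C=C | intermediate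
25 | B-alkyl-9-BBN from 24 (boron on C8) | I/C=C(\C)C[C@@H](OC(C)=O)[C@H]([C@H](C)CCC=C(C)C)[C@@H](C1SCCCS1)C(O[Si](C)(C)C(C)(C)C)CCB1C2CCCC1CCC2 | intermediate
26 | (E)-cyclononene: C1–OTBS, C2-dithianyl, C3 side chain, C4–OAc | CC(=O)O[C@@H]1C/C(C)=C/CCC(O[Si](C)(C)C(C)(C)C)[C@H](C2SCCCS2)[C@H]1[C@H](C)CCC=C(C)C | intermediate
27 | ring alcohol (C1–OH) | CC(=O)O[C@@H]1C/C(C)=C/CCC(O)[C@H](C2SCCCS2)[C@H]1[C@H](C)CCC=C(C)C | intermediate
28 | ring ketone (C1=O) | CC(=O)O[C@@H]1C/C(C)=C/CCC(=O)[C@H](C2SCCCS2)[C@H]1[C@H](C)CCC=C(C)C | intermediate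
29 | enol triflate C1(OTf)=C9 | CC(=O)O[C@@H]1C/C(C)=C/C/C=C(/OS(=O)(=O)C(F)(F)F)[C@H](C2SCCCS2)[C@H]1[C@H](C)CCC=C(C)C | intermediate
30 | enal with C19 as 1,3-dithiane | CC(=O)O[C@@H]1C/C(C)=C/C/C=C(/C=O)[C@H](C2SCCCS2)[C@H]1[C@H](C)CCC=C(C)C | intermediate
31 | target dialdehyde (2R,3R,4R,10R) | CC(=O)O[C@@H]1C/C(C)=C/C/C=C(/C=O)[C@H](C=O)[C@H]1[C@H](C)CCC=C(C)C | target

Total step count: 18. Longest linear sequence: 18 steps (1 → 31).

Steps most likely to fail

Step 3. Ionisation of the allylic acetal, enolisation or over-silylation at C3, or a sluggish dearomative shift could erode the chirality transfer, and premature loss of the silyl ketene acetal would spoil the regioselective reduction. The fallback sets out from 2 and uses the classical acyclic rearrangement. Esterification of 2 with commercial 4-(dimethylamino)-4-oxobutanoic acid (DCC, DMAP) should give (2S,3E)-pent-3-en-2-yl 4-(dimethylamino)-4-oxobutanoate F1. Ireland–Claisen rearrangement through the Z(O)-enolate (LDA, THF/DMPU, TMSCl, −78 °C → rt; same chair) should give (2S,3R,4E)-2-[2-(dimethylamino)-2-oxoethyl]-3-methylhex-4-enoic acid F2. Reduction of the acid through its mixed anhydride (ClCO2Et, Et3N; NaBH4) should give (3S,4R,5E)-3-(hydroxymethyl)-N,N,4-trimethylhept-5-enamide F3, which lactonises with TsOH in refluxing toluene and comes back to the route at 8.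

Step 13. Oligomerisation, protodeboronation or β-hydride loss may outcompete closure of the strained (E)-cyclononene. The fallback sets out from 24 and closes the ring by carbonyl addition instead. Hydroboration–oxidation (9-BBN; NaBO3) should give the C8 primary alcohol F5, and Parikh–Doering oxidation the C8 aldehyde F6. Intramolecular Nozaki–Hiyama–Kishi coupling (CrCl2, NiCl2 cat., DMSO/THF, high dilution) should give the cyclic allylic alcohol F7, which is acetylated to the allylic acetate F8. Palladium-catalysed hydride displacement (Pd(PPh3)4, Bu3SnH, hydride to the less substituted terminus C8) then comes back to the route at 26.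

Step 6. Retro-aldol cleavage or β-elimination during dianion formation, or poor facial selectivity in the protonation, would leave the C2 epimer. The fallback sets out from 14, isolated by quenching directly after the aldol addition. Silylation (TBSOTf, 2,6-lutidine) should give the trans silyl ether lactone F4. Its mono-enolate (LiHMDS, THF, −78 °C, short contact) is then protonated kinetically with 2,6-di-tert-butylphenol from the face opposite the C3 substituent, which comes back to the route at 16.

Further compounds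
F1 | step 3 | (2S,3E)-pent-3-en-2-yl 4-(dimethylamino)-4-oxobutanoate | C/C=C/[C@H](C)OC(=O)CCC(=O)N(C)C
F2 | step 3 | (2S,3R,4E)-2-[2-(dimethylamino)-2-oxoethyl]-3-methylhex-4-enoic acid | OC(=O)[C@@H](CC(=O)N(C)C)[C@H](C)/C=C/C
F3 | step 3 | (3S,4R,5E)-3-(hydroxymethyl)-N,N,4-trimethylhept-5-enamide | OC[C@@H](CC(=O)N(C)C)[C@H](C)/C=C/C
F4 | step 6 | trans silyl ether lactone (C2 epimer of 16) | O=C1OC[C@H]([C@H](C)CCC=C(C)C)[C@H]1C(O[Si](C)(C)C(C)(C)C)C=C
F5 | step 13 | C8 primary alcohol from 24 | I/C=C(\C)C[C@@H](OC(C)=O)[C@H]([C@H](C)CCC=C(C)C)[C@@H](C1SCCCS1)C(O[Si](C)(C)C(C)(C)C)CCO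
F6 | step 13 | C8 aldehyde | I/C=C(\C)C[C@@H](OC(C)=O)[C@H]([C@H](C)CCC=C(C)C)[C@@H](C1SCCCS1)C(O[Si](C)(C)C(C)(C)C)CC=O
F7 | step 13 | cyclic allylic alcohol (C8–OH) | CC(=O)O[C@@H]1C/C(C)=C/C(O)CC(O[Si](C)(C)C(C)(C)C)[C@H](C2SCCCS2)[C@H]1[C@H](C)CCC=C(C)C
F8 | step 13 | cyclic allylic acetate (C8–OAc) | CC(=O)O[C@@H]1C/C(C)=C/C(OC(C)=O)CC(O[Si](C)(C)C(C)(C)C)[C@H](C2SCCCS2)[C@H]1[C@H](C)CCC=C(C)C
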